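**Assumptions (one line each)**
- Only skeleton-building starting materials, intermediates and the target are numbered; catalysts, bases and protecting-group reagents appear in the Conditions and "Reagents that add atoms" lines.
- The target SMILES corresponds to the trans-(1S,2R) isomer in 1-aryl-1,2-dihydronaphthalene numbering, which is (3R,4S) in naphthalene-2-carbaldehyde numbering.

**Retrosynthetic overview**
1. Vitedoin A (11) ⇐ tris-silyl ether 10 by global desilylation.
2. 10 ⇐ 2-benzylbenzaldehyde 6 + γ-silyloxy enal 9 by a light-driven photoenolization / chiral iminium–enamine cascade (formal asymmetric [4+2], then dehydration). This forms C1–C2 and C3=C4 and sets both stereocenters in one step.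
3. 6 ⇐ aryl iodide 3 + benzylic chloride 5 (Negishi sp2–sp3 coupling). The awkward C8a–C1 bond ortho to OMe is therefore made by cross-coupling, not by a Friedel–Crafts or oxidative-coupling closure that would go para to OMe.
4. 3 and 5 both come from TIPS-vanillin 2 (directed ortho-metalation/iodination; reduction/chlorination). 9 comes from cross-metathesis of 7 and 8.
5. Ring order: both benzene rings are bought as vanillin; the dihydronaphthalene carbocycle is the only ring built, and it is built last.

**Route**

Step 1
Reactants: 1, vanillin (4-hydroxy-3-methoxybenzaldehyde)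
Product: 2, 3-methoxy-4-(triisopropylsilyloxy)benzaldehyde
Conditions: TIPSCl, imidazole, DMF, 0 °C → rt
Reagents that add atoms: triisopropylsilyl chloride, CC(C)[Si](Cl)(C(C)C)C(C)C
Why: Standard phenol O-silylation; the bulky, non-coordinating OTIPS group survives organolithiums, is a poor ortho-director, and is removed by fluoride at the end.

Step 2
Reactants: 2
Product: 3, 2-iodo-3-methoxy-4-(triisopropylsilyloxy)benzaldehyde
Conditions: LiN(Me)CH2CH2NMe2, THF, −20 °C; n-BuLi (3 equiv), −20 °C, 18 h; I2, −78 °C → rt; aq. Na2S2O3 / dil. HCl
Reagents that add atoms: iodine, II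
Why: Comins α-amino-alkoxide directed ortho-metalation; the in situ masked CHO and the 3-OMe cooperatively direct lithiation to C2 between them (OTIPS blocks and does not direct to C5), iodine traps the aryllithium, and work-up regenerates the aldehyde.

Step 3
Reactants: 2
Product: 4, [3-methoxy-4-(triisopropylsilyloxy)phenyl]methanol
Conditions: NaBH4, MeOH/THF, 0 °C
Reagents that add atoms: none (hydride only)
Why: Chemoselective borohydride reduction of the aldehyde; the aryl TIPS ether is inert.

Step 4
Reactants: 4
Product: 5, [4-(chloromethyl)-2-methoxyphenoxy]triisopropylsilane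
Conditions: SOCl2, pyridine, CH2Cl2, 0 °C; used crude
Reagents that add atoms: thionyl chloride, O=S(Cl)Cl
Why: Deoxychlorination of an electron-rich benzylic alcohol via the chlorosulfite; the chloride (not the bromide) is chosen to minimise Wurtz coupling during zinc insertion.

Step 5
Reactants: 3 and 5
Product: 6, 3-methoxy-2-[3-methoxy-4-(triisopropylsilyloxy)benzyl]-4-(triisopropylsilyloxy)benzaldehyde
Conditions: 5, Zn dust, LiCl, THF, 25 °C (gives ArCH2ZnCl·LiCl); then slow addition to 3, Pd(OAc)2 (2 mol %), SPhos (4 mol %), THF, 0 → 25 °C
Reagents that add atoms: none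
Why: LiCl-mediated zinc insertion followed by Negishi sp2–sp3 cross-coupling; Pd/SPhos couples the di-ortho-substituted iodide within minutes, faster than uncatalysed addition of the benzylzinc to the hindered, electron-rich aldehyde.

Step 6
Reactants: 7, allyloxy(tert-butyl)dimethylsilane, and 8, (E)-crotonaldehyde (3 equiv)
Product: 9, (E)-4-(tert-butyldimethylsilyloxy)but-2-enal
Conditions: Hoveyda–Grubbs II (2 mol %), CH2Cl2, 40 °C
Reagents that add atoms: none
Why: Olefin cross-metathesis of a type-I allyl ether with an enal; it is E-selective and driven by loss of propene.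

Step 7 (key step)
Reactants: 6 and 9 (2 equiv)
Product: 10, (3R,4S)-3-[(tert-butyldimethylsilyloxy)methyl]-5-methoxy-4-[3-methoxy-4-(triisopropylsilyloxy)phenyl]-6-(triisopropylsilyloxy)-3,4-dihydronaphthalene-2-carbaldehyde (3,4-trans)
Conditions: (R)-α,α-bis[3,5-bis(trifluoromethyl)phenyl]prolinol TMS ether (20 mol %), PhCO2H (20 mol %), degassed toluene (0.05 M, thin-film/flow), 365 nm LED, 0 °C; then dark, 25 °C to complete dehydration
Reagents that add atoms: none (water is lost)
Why: Proposed new method: 365 nm n→π* excitation of 6 causes 1,5-H transfer from the diarylmethane C–H to give the long-lived (E,E)-hydroxy-o-quinodimethane (OH and aryl both "outside"), and this electron-rich diene is trapped by the LUMO-lowered (E)-iminium ion of 9; the benzylic terminus bonds to Cβ on the face opposite the catalyst's CAr2OTMS group (the (R)-catalyst gives the R centre bearing CH2OTBS) through an iminium-endo formal [4+2] (Michael, then aldol) transition state that puts CH2OTBS exo and so trans to the outside aryl (giving the S aryl-bearing centre), after which the β-hydroxy iminium/enamine loses water by E1cB and hydrolyses to the conjugated enal; the closest known reaction types are photoenolization/Diels–Alder of 2-benzylbenzaldehydes with trans dienophiles (1,2-trans 1-aryltetralin-4-ols), light-driven secondary-amine-catalysed enantioselective addition of 2-alkylbenzophenone photoenols to enal iminium ions, and iminium–enamine Michael/aldol-condensation cascades of salicylaldehydes with enals to 2H-chromene-3-carbaldehydes.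

Step 8
Reactants: 10
Product: 11, vitedoin A, (3R,4S)-6-hydroxy-4-(4-hydroxy-3-methoxyphenyl)-3-(hydroxymethyl)-5-methoxy-3,4-dihydronaphthalene-2-carbaldehyde
Conditions: TBAF (4 equiv), AcOH (4 equiv), THF, 0 °C → rt, under Ar
Reagents that add atoms: none
Why: Buffered fluoride desilylation removes both aryl TIPS ethers and the primary TBS ether; neither stereocenter is epimerisable here (one is doubly benzylic, the other is α′ to a cross-conjugated enal), and buffering plus inert atmosphere suppresses aromatisation.

**Compound list**
1 | vanillin | COc1cc(C=O)ccc1O | starting material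
2 | 3-methoxy-4-(triisopropylsilyloxy)benzaldehyde | COc1cc(C=O)ccc1O[Si](C(C)C)(C(C)C)C(C)C | intermediate
3 | 2-iodo-3-methoxy-4-(triisopropylsilyloxy)benzaldehyde | COc1c(I)c(C=O)ccc1O[Si](C(C)C)(C(C)C)C(C)C | intermediate
4 | [3-methoxy-4-(triisopropylsilyloxy)phenyl]methanol | COc1cc(CO)ccc1O[Si](C(C)C)(C(C)C)C(C)C | intermediate
5 | [4-(chloromethyl)-2-methoxyphenoxy]triisopropylsilane | COc1cc(CCl)ccc1O[Si](C(C)C)(C(C)C)C(C)C | intermediate
6 | 3-methoxy-2-[3-methoxy-4-(triisopropylsilyloxy)benzyl]-4-(triisopropylsilyloxy)benzaldehyde | COc1cc(Cc2c(C=O)ccc(O[Si](C(C)C)(C(C)C)C(C)C)c2OC)ccc1O[Si](C(C)C)(C(C)C)C(C)C | intermediate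
7 | allyloxy(tert-butyl)dimethylsilane | C=CCO[Si](C)(C)C(C)(C)C | starting material
8 | (E)-crotonaldehyde | C/C=C/C=O | starting material
9 | (E)-4-(tert-butyldimethylsilyloxy)but-2-enal | O=C/C=C/CO[Si](C)(C)C(C)(C)C | intermediate
10 | tris-silyl vitedoin A (3R,4S, trans) | COc1cc([C@H]2c3c(ccc(O[Si](C(C)C)(C(C)C)C(C)C)c3OC)C=C(C=O)[C@@H]2CO[Si](C)(C)C(C)(C)C)ccc1O[Si](C(C)C)(C(C)C)C(C)C | intermediate
11 | vitedoin A | COc1cc([C@H]2c3c(ccc(O)c3OC)C=C(C=O)[C@@H]2CO)ccc1O | target

**Totals**
- Total steps: 8
- Longest linear sequence: 6 steps (1 → 2 → 4 → 5 → 6 → 10 → 11; steps 1, 3, 4, 5, 7, 8)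

**Three steps most likely to fail, with fallbacks**
1. **Step 7 (photo-organocatalytic cascade).** Risks are a racemic background cycloaddition with free enal, imperfect endo/exo (trans/cis) control, inefficient photoenolization of the electron-rich aldehyde, and product absorption at 365 nm. Fallback: switch to an auxiliary-controlled photoenolization/Diels–Alder of 6 with a chiral fumarate diester (lactate- or menthol-derived), which has direct precedent for 1,2-trans adducts of 2-benzylbenzaldehydes. Then dehydrate the C4-OH, reduce both esters with DIBAL, oxidise only the allylic alcohol with MnO2 to the enal, and desilylate.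
2. **Step 2 (directed ortho-metalation/iodination).** Risks are C2 versus C5 regioselectivity and TIPS survival under excess n-BuLi. Fallback: drop metalation and start from commercial 2-bromo-3,4-dimethoxybenzaldehyde, with regioselective nucleophilic demethylation of the OMe para to CHO (NaSEt or LiCl, DMF) and TIPS protection to give the bromo analogue of 3.
3. **Step 5 (Negishi coupling beside a free aldehyde).** Risks are benzylzinc addition to CHO and bibenzyl homocoupling. Fallback: reverse the polarity and merge with step 2. Keep the aldehyde masked as the α-amino alkoxide, transmetalate the C2-aryllithium to zinc or copper, and couple it in the same pot with benzylic chloride 5 as the electrophile, so that no free carbonyl ever meets an organometallic.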